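18.1 % of the G charged still stands in the ash run at 4.00 min, and 18.5 % stood there already at 0.500 min, while D climbs from 6.2 % to 21.4 % over the same time.

| flask | G | E | Q | remark | time |
|---|---|---|---|---|---|
| ash | 0.50 mM | 0.525 mM | 0.525 mM | run made earlier |  |
| alder | 0.25 mM | 0.525 mM | 0.525 mM | run made earlier |  |
| larch | 1 mM | 0.525 mM | 0.525 mM | run made earlier |  |
| elm | 0.50 mM | 0.525 mM | 1.1 mM | run made earlier |  |
| ochre | 0.50 mM | 0.525 mM (fed, over 2.5 min) | 0.525 mM | all else is in the flask from the start; the feed brings no volume worth counting | 4.0 min |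
| green | 0.50 mM | 0.525 mM | 0.525 mM | everything together at the start | 4.0 min |
| grey | 0.50 mM (fed, over 2.5 min) | 0.525 mM | 0.525 mM | all else is in the flask from the start; the feed brings no volume worth counting | 4.0 min |
| amber | 0.50 mM (fed, over 40 s) | 0.525 mM | 0.525 mM | all else is in the flask from the start; the feed brings no volume worth counting | 4.0 min |

| run | time / min | D / % | G / % |
|---|---|---|---|
| ash | 0.500 | 6.2 | 18.5 |
| ash | 1.00 | 11.6 | 17.9 |
| ash | 1.50 | 14.8 | 17.6 |
| ash | 2.50 | 18.8 | 18.3 |
| ash | 3.00 | 19.9 | 18.0 |
| ash | 4.00 | 21.4 | 18.1 |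
| alder | 0.250 | 5.5 | 4.9 |
| alder | 0.667 | 18.6 | 0.9 |
| alder | 1.33 | 36.5 | 0.5 |
| alder | 2.00 | 48.9 | 0.7 |
| alder | 3.00 | 60.9 | 0.1 |
| alder | 4.00 | 68.5 | 0.4 |
| alder | 5.00 | 74.4 | 0.1 |
| larch | 0.417 | 1.2 | 52.2 |
| larch | 0.667 | 2.1 | 51.9 |
| larch | 0.833 | 2.3 | 51.7 |
| larch | 1.33 | 3.5 | 51.9 |
| larch | 2.00 | 3.7 | 52.2 |
| larch | 3.00 | 4.5 | 52.0 |
| larch | 5.00 | 4.3 | 52.2 |
| elm | 0.417 | 16.6 | 0 |
| elm | 0.667 | 27.9 | 0.3 |
| elm | 1.33 | 49.5 | 0 |
| elm | 2.50 | 67.9 | 0.2 |
| elm | 5.00 | 83.7 | 0.4 |

(each reading ± 0.3 percentage points)

- the earlier runs were read with a standard deviation of 0.3 percentage points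
- a reading or a percentage of D counts all its forms, free or not

- which flask leads in amount of D, in percent of the G charged ("all alike" within 1.5 percentage points) (ochre / green / grey / amber / all alike)
- how much D is there at the end, in percent of the G charged: ochre
- how much D is there at the end, in percent of the G charged: green
- how much D is there at the end, in percent of the G charged: grey
- how much D is there at the end, in percent of the G charged: amber

I read two clocks in ash: G stops being taken before the first reading, and D goes on forming after that, over minutes. I take it that G and E compete for Q, one Q each, and that Q is used up. In ash, then, G has taken 0.409 mM of the 0.525 mM of Q and E has taken 0.116 mM. The ratio of the logarithms of what is left of each is the selectivity factor S. It reads 6.88 in ash and 6.93 in larch, while S = 1 is the symmetric case. From S I take the even-split concentration c*, the cG at which G and E, with E at its charge, take Q at equal rates: c* = cE/S = 0.0763 mM.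

Alder, charged with less G than ash, has a G share of Q near half and holds 0.171 mM of D at 4.00 min, while ash has a share of 77.9 % and 0.107 mM of D at 4.00 min.

Now the ladder. In ash, G's taking ends within 0.500 min, which is shorter than the quick feed of 40 s, and that feed is shorter than the slow one of 2.5 min. D in ash is still rising at 4.00 min. Green has the charges of ash, so I expect it to repeat ash, starting at 6.55 times c*. Counting no loss, amber's feed brings c* in 0.102 min, sooner than grey's 0.382 min. I expect G's share near even in amber and below even in grey. In ochre, where cE starts low, I expect it above the share in ash. My choice is amber.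

The forecast also says amber, with ochre 4.8 %, green 21.5 %, grey 25 % and amber 33 %, calling amber “the balanced alder-like case”.

Amber leads with 34.1 %, ahead of grey at 25.1 %, green at 21.1 % and ochre at 6.47 %.

    Q + E → J (k = 140 M⁻¹ s⁻¹)
    G + Q → X (k = 990 M⁻¹ s⁻¹)
    Z ⇌ D, rate k3*(cs3 - [D]) while solid is left; crystals form when [D] > cs3 (solubility = 0.0540 mM, k = 0.930 s⁻¹)
    X + J → D (k = 33.0 M⁻¹ s⁻¹)

Amber's figure has moved by 5 points when cQ stands at 0.467 mM or 0.582 mM. At the end of amber, 53 % of G and 45 % of E are left with Q at 0 %, so G has taken 45.0 % of the Q in the flask whose feed, counted without loss, brings c* in 0.102 min. Grey, whose feed, counted the same way, brings c* in 0.382 min, ends with 71 % of G left, and there G has taken 27.7 % of the Q.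

The readings were generated by integration for an exercise; noise was put on by code.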